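**Retrosynthetic overview**

1. The target 31 is an α-methylene-γ-lactone (O–C12(=O)–C11(=C13H2)–C7–C6) trans-fused through the C6–C7 bond to a ten-membered carbocycle (C1–C10) that holds a ring-cis C1=C10 alkene.
2. Key disconnection: the shared C6–C7 bond, made by a CrCl2 allylation/lactonisation cascade of the open-chain ω-formyl (Z)-2-(bromomethyl)enoate 24. The carbocycle closes first and the lactone second, in the same flask.
3. Enabling feature: the two fusion atoms C6 and C7 are the carbinol and allylic carbons of the array O–C6–C7–C11(=C13)–C12=O, which is the retron of a carbonyl allylation by a 2-(bromomethyl)enoate. The cis C1=C10 alkene is a built-in turn, and the oxygenated C8 next to C7 steers the faces.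
4. Precursor 24: C7=C11 by Morita–Baylis–Hillman reaction and SN2' bromination; C1=C10 by Horner–Wadsworth–Emmons reaction of lactone phosphonate 14 (C8 from (S)-glycidol) with lactol 9 (C4 from an Evans allylation).
5. After the cascade: PMB to isobutyrate exchange at O8, then desilylation.

Key step: step 17

Assumption: the allylchromium formed from the (Z)-bromide is taken to interconvert its two geometries by 1,3-metal shifts faster than it cyclises, as simple allylchromium reagents do, so that the chair with both ring bonds equatorial decides the C6/C7 relationship.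

Numbering in the text: positions in open-chain compounds carry the germacrane numbers of the target (C1=C10 alkene, C4 bearing C15, C6 lactone carbinol, C7 ring fusion, C8 acyloxy carbon, C11/C12/C13 lactone α-carbon, carbonyl and methylene, C14 on C10).

**Route**

Step 1
Reactants: 1 (S)-4-benzyloxazolidin-2-one; 2 methyl 5-chloro-5-oxopentanoate
Product: 3 methyl 5-[(4S)-4-benzyl-2-oxo-1,3-oxazolidin-3-yl]-5-oxopentanoate
Conditions: n-BuLi, THF, −78 °C; then 2, −78 → 0 °C
Reagents that add atoms: none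
Why: N-acylation of the lithiated oxazolidinone by the acid chloride, which is far more electrophilic than the methyl ester; no stereocentre is formed.

Step 2
Reactants: 3 methyl 5-[(4S)-4-benzyl-2-oxo-1,3-oxazolidin-3-yl]-5-oxopentanoate; 4 allyl iodide
Product: 5 methyl (4R)-4-{[(4S)-4-benzyl-2-oxo-1,3-oxazolidin-3-yl]carbonyl}hept-6-enoate
Conditions: NaN(SiMe3)2, THF, −78 °C; then 4, −78 → −45 °C
Reagents that add atoms: none
Why: Evans asymmetric alkylation, in which the imide (more acidic than the ester) gives the chelated Z sodium enolate and allyl iodide enters on the face opposite the benzyl group, setting C4 as R.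

Step 3
Reactants: 5 methyl (4R)-4-{[(4S)-4-benzyl-2-oxo-1,3-oxazolidin-3-yl]carbonyl}hept-6-enoate
Product: 6 methyl (4R)-4-{[(4S)-4-benzyl-2-oxo-1,3-oxazolidin-3-yl]carbonyl}-6,6-dimethoxyhexanoate
Conditions: O3, CH2Cl2/MeOH, −78 °C; Me2S, −78 °C → rt; then HC(OMe)3, TsOH·H2O (cat.), rt
Reagents that add atoms: trimethyl orthoformate COC(OC)OC; methanol CO
Why: Ozonolysis of the only alkene with reductive work-up gives the C6 aldehyde, which is acetalised in the same flask while imide and ester are inert to acidic methanol; the C4 centre is not touched.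

Step 4
Reactants: 6 methyl (4R)-4-{[(4S)-4-benzyl-2-oxo-1,3-oxazolidin-3-yl]carbonyl}-6,6-dimethoxyhexanoate
Product: 8 (5R)-5-(2,2-dimethoxyethyl)oxan-2-one, via hydroxy ester 7 (not isolated)
Conditions: NaBH4, THF/H2O, 0 °C → rt; then DBU (cat.), toluene, 80 °C
Reagents that add atoms: none
Why: Chemoselective borohydride cleavage of the activated imide releases the auxiliary and the C15 alcohol, and base-catalysed 6-exo-trig lactonisation onto the methyl ester follows, base being chosen because acid would transacetalise the γ-hydroxy acetal; C4 is unchanged.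

Step 5
Reactants: 8 (5R)-5-(2,2-dimethoxyethyl)oxan-2-one
Product: 9 (5R)-5-(2,2-dimethoxyethyl)oxan-2-ol (anomer mixture)
Conditions: i-Bu2AlH, CH2Cl2, −78 °C
Reagents that add atoms: none
Why: Partial reduction of a δ-lactone to the lactol, whose tetrahedral aluminium hemiacetal is stable at low temperature; the lactol masks the C1 aldehyde and O15 together.

Step 6
Reactants: 10 (S)-glycidol
Product: 11 (2R)-2-{[(4-methoxyphenyl)methoxy]methyl}oxirane
Conditions: NaH, 4-methoxybenzyl chloride, Bu4NI (cat.), DMF, 0 °C → rt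
Reagents that add atoms: 4-methoxybenzyl chloride COc1ccc(CCl)cc1
Why: Williamson etherification at oxygen leaves the epoxide carbon untouched, and the descriptor changes from S to R only through the CIP priorities.

Step 7
Reactants: 11 (2R)-2-{[(4-methoxyphenyl)methoxy]methyl}oxirane; 12 triethyl phosphonoacetate
Product: 14 diethyl [(5R)-5-{[(4-methoxyphenyl)methoxy]methyl}-2-oxooxolan-3-yl]phosphonate (C3 epimers), via alkoxide adduct 13 (not isolated)
Conditions: NaH, toluene, 0 → 100 °C; then AcOH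
Reagents that add atoms: none
Why: SN2 opening of the epoxide at its unhindered CH2 (C9) by the phosphonoacetate carbanion and 5-exo-trig lactonisation of the resulting alkoxide onto the ethyl ester; C8 comes unchanged from glycidol and the phosphonate-bearing carbon is an epimer mixture that disappears in step 8.

Step 8
Reactants: 9 (5R)-5-(2,2-dimethoxyethyl)oxan-2-ol; 14 diethyl [(5R)-5-{[(4-methoxyphenyl)methoxy]methyl}-2-oxooxolan-3-yl]phosphonate
Product: 15 (3E,5R)-3-[(4R)-4-(hydroxymethyl)-6,6-dimethoxyhexylidene]-5-{[(4-methoxyphenyl)methoxy]methyl}oxolan-2-one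
Conditions: LiCl, DBU, MeCN, 0 °C → rt
Reagents that add atoms: none
Why: Horner–Wadsworth–Emmons olefination of the open hydroxy-aldehyde form of the lactol under Masamune–Roush conditions, expected to favour the E alkylidene lactone (C2 trans to the lactone carbonyl, hence cis to C9), which is the ring-cis C1=C10 geometry of the target.

Step 9
Reactants: 15 (3E,5R)-3-[(4R)-4-(hydroxymethyl)-6,6-dimethoxyhexylidene]-5-{[(4-methoxyphenyl)methoxy]methyl}oxolan-2-one
Product: 16 (2R,4E,8R)-4,8-bis(hydroxymethyl)-10,10-dimethoxy-1-[(4-methoxyphenyl)methoxy]dec-4-en-2-ol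
Conditions: i-Bu2AlH (excess), CH2Cl2, −78 → 0 °C
Reagents that add atoms: none
Why: Exhaustive 1,2-reduction of the α-alkylidene lactone by an electrophilic hydride gives the allylic C14 alcohol and frees O8 without touching the alkene geometry or the acetal.

Step 10
Reactants: 16 (2R,4E,8R)-4,8-bis(hydroxymethyl)-10,10-dimethoxy-1-[(4-methoxyphenyl)methoxy]dec-4-en-2-ol
Product: 17 (2R,4E,8R)-4,8-bis({[tert-butyl(dimethyl)silyl]oxy}methyl)-10,10-dimethoxy-1-[(4-methoxyphenyl)methoxy]dec-4-en-2-ol
Conditions: TBSCl (2.1 equiv), imidazole, CH2Cl2, −20 → 0 °C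
Reagents that add atoms: tert-butyldimethylsilyl chloride CC(C)(C)[Si](C)(C)Cl
Why: Silylation is much faster at the two primary hydroxyls (O14, O15) than at the secondary O8 hydroxyl flanked by the PMB-oxymethyl group.

Step 11
Reactants: 17 (2R,4E,8R)-4,8-bis({[tert-butyl(dimethyl)silyl]oxy}methyl)-10,10-dimethoxy-1-[(4-methoxyphenyl)methoxy]dec-4-en-2-ol
Product: 18 (4R)-4-[(2E,6R)-2,6-bis({[tert-butyl(dimethyl)silyl]oxy}methyl)-8,8-dimethoxyoct-2-en-1-yl]-2-(4-methoxyphenyl)-1,3-dioxolane (acetal epimers)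
Conditions: DDQ, 4 Å molecular sieves, CH2Cl2, 0 °C
Reagents that add atoms: none
Why: Anhydrous DDQ oxidation of the PMB ether gives an oxocarbenium ion that is trapped by the neighbouring O8 hydroxyl as the five-membered 4-methoxybenzylidene acetal (oxidative acetalisation).

Step 12
Reactants: 18 (4R)-4-[(2E,6R)-2,6-bis({[tert-butyl(dimethyl)silyl]oxy}methyl)-8,8-dimethoxyoct-2-en-1-yl]-2-(4-methoxyphenyl)-1,3-dioxolane
Product: 19 (2R,4E,8R)-4,8-bis({[tert-butyl(dimethyl)silyl]oxy}methyl)-10,10-dimethoxy-2-[(4-methoxyphenyl)methoxy]dec-4-en-1-ol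
Conditions: i-Bu2AlH, CH2Cl2, −78 → −20 °C
Reagents that add atoms: none
Why: Regioselective reductive opening of the arylidene acetal, in which aluminium binds the less hindered primary oxygen and hydride delivery leaves the PMB ether on the secondary O8 and the primary C7 alcohol free.

Step 13
Reactants: 19 (2R,4E,8R)-4,8-bis({[tert-butyl(dimethyl)silyl]oxy}methyl)-10,10-dimethoxy-2-[(4-methoxyphenyl)methoxy]dec-4-en-1-ol
Product: 20 (2R,4E,8R)-4,8-bis({[tert-butyl(dimethyl)silyl]oxy}methyl)-10,10-dimethoxy-2-[(4-methoxyphenyl)methoxy]dec-4-enal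
Conditions: Dess–Martin periodinane, NaHCO3, CH2Cl2, 0 °C → rt
Reagents that add atoms: none
Why: Dess–Martin oxidation under buffered, non-basic conditions gives the α-alkoxy aldehyde without epimerising C8; the aldehyde is used directly.

Step 14
Reactants: 20 (2R,4E,8R)-4,8-bis({[tert-butyl(dimethyl)silyl]oxy}methyl)-10,10-dimethoxy-2-[(4-methoxyphenyl)methoxy]dec-4-enal; 21 methyl acrylate
Product: 22 methyl (4R,6E,10R)-6,10-bis({[tert-butyl(dimethyl)silyl]oxy}methyl)-3-hydroxy-12,12-dimethoxy-4-[(4-methoxyphenyl)methoxy]-2-methylidenedodec-6-enoate (C3 epimers)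
Conditions: DABCO, methyl acrylate (excess, neat), rt
Reagents that add atoms: none
Why: Morita–Baylis–Hillman reaction of an activated α-alkoxy aldehyde; the new C7 carbinol forms as an epimer mixture that does not matter because C7 becomes sp2 in step 15.

Step 15
Reactants: 22 methyl (4R,6E,10R)-6,10-bis({[tert-butyl(dimethyl)silyl]oxy}methyl)-3-hydroxy-12,12-dimethoxy-4-[(4-methoxyphenyl)methoxy]-2-methylidenedodec-6-enoate
Product: 23 methyl (2Z,4R,6E,10R)-2-(bromomethyl)-6,10-bis({[tert-butyl(dimethyl)silyl]oxy}methyl)-12,12-dimethoxy-4-[(4-methoxyphenyl)methoxy]dodeca-2,6-dienoate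
Conditions: NBS, Me2S, CH2Cl2, 0 °C → rt
Reagents that add atoms: N-bromosuccinimide O=C1CCC(=O)N1Br
Why: SN2' bromination of a Baylis–Hillman alcohol, in which the alkoxysulfonium salt formed with bromodimethylsulfonium bromide is displaced by bromide with allylic transposition to the (Z)-2-(bromomethyl)enoate (C8 cis to CH2Br), under neutral conditions that spare the silyl ethers and the acetal.

Step 16
Reactants: 23 methyl (2Z,4R,6E,10R)-2-(bromomethyl)-6,10-bis({[tert-butyl(dimethyl)silyl]oxy}methyl)-12,12-dimethoxy-4-[(4-methoxyphenyl)methoxy]dodeca-2,6-dienoate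
Product: 24 methyl (2Z,4R,6E,10R)-2-(bromomethyl)-6,10-bis({[tert-butyl(dimethyl)silyl]oxy}methyl)-4-[(4-methoxyphenyl)methoxy]-12-oxododeca-2,6-dienoate
Conditions: PPTS (cat.), acetone/H2O, 40 °C
Reagents that add atoms: water O
Why: Mild acid-catalysed hydrolysis of the acyclic dimethyl acetal unmasks the C6 aldehyde under conditions that primary TBS ethers, the PMB ether and the allylic bromide should survive.

Step 17
Reactants: 24 methyl (2Z,4R,6E,10R)-2-(bromomethyl)-6,10-bis({[tert-butyl(dimethyl)silyl]oxy}methyl)-4-[(4-methoxyphenyl)methoxy]-12-oxododeca-2,6-dienoate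
Product: 27 (3aR,4R,6E,10R,11aR)-6,10-bis({[tert-butyl(dimethyl)silyl]oxy}methyl)-4-[(4-methoxyphenyl)methoxy]-3-methylidene-3a,4,5,8,9,10,11,11a-octahydrocyclodeca[b]furan-2(3H)-one, via allylchromium species 25 (not isolated), via chromium alkoxide 26 (not isolated)
Conditions: CrCl2 (10 equiv), THF, rt, slow addition of 24 to 0.002 M final concentration; then aq. NH4Cl
Reagents that add atoms: none
Why: CrCl2 reduces the allylic C13–Br bond in two one-electron steps to a trivalent allylchromium that adds through its γ-carbon C7 to the tethered C6 aldehyde in a chair Zimmerman–Traxler transition state (intramolecular Nozaki–Hiyama–Kishi allylation), after which the chromium alkoxide at O6 acylates on the C12 methyl ester; the closest known reaction type is the chromium-mediated lactone synthesis from 2-(bromomethyl)acrylates and aldehydes and its use to close ten-membered germacranolide carbocycles. The carbocycle closes by C7–C6 bond formation onto the carbonyl (10-exo-trig, with allylic transposition placing C11=C13 outside the ring), and the lactone closes by 5-exo-trig acyl substitution with loss of methoxide. C6 and C7 are set relative to each other by the chair, in which the two ring bonds C6–C5 and C7–C8 both sit equatorial once the allylchromium has equilibrated to the geometry with C8 anti to CH2Cr, giving the 6,7-anti adduct and hence the trans-fused lactone. Their absolute sense is set by the C8 stereocentre: allylic 1,3-strain holds H8 in the allyl plane, the ring chain through C9 lies antiperiplanar to the forming bond and the PMB ether sits outside, so C6 adds to the C7 face that gives the 7,8 relationship of the target. The step needs ring closure over oligomerisation, which the cis C1=C10 turn and high dilution secure, γ- over α-attack, which is inherent to allylchromium reagents, and lactonisation at O6 only, which the PMB ether on O8 secures.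

Step 18
Reactants: 27 (3aR,4R,6E,10R,11aR)-6,10-bis({[tert-butyl(dimethyl)silyl]oxy}methyl)-4-[(4-methoxyphenyl)methoxy]-3-methylidene-3a,4,5,8,9,10,11,11a-octahydrocyclodeca[b]furan-2(3H)-one
Product: 28 (3aR,4R,6E,10R,11aR)-6,10-bis({[tert-butyl(dimethyl)silyl]oxy}methyl)-4-hydroxy-3-methylidene-3a,4,5,8,9,10,11,11a-octahydrocyclodeca[b]furan-2(3H)-one
Conditions: DDQ, CH2Cl2/pH 7 buffer, 0 °C → rt
Reagents that add atoms: none
Why: Oxidative cleavage of the PMB ether by DDQ is orthogonal to the silyl ethers, the methylene lactone and the trisubstituted alkene, and frees only O8.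

Step 19
Reactants: 28 (3aR,4R,6E,10R,11aR)-6,10-bis({[tert-butyl(dimethyl)silyl]oxy}methyl)-4-hydroxy-3-methylidene-3a,4,5,8,9,10,11,11a-octahydrocyclodeca[b]furan-2(3H)-one; 29 isobutyric anhydride
Product: 30 (3aS,4R,6E,10R,11aR)-6,10-bis({[tert-butyl(dimethyl)silyl]oxy}methyl)-3-methylidene-2-oxo-2,3,3a,4,5,8,9,10,11,11a-decahydrocyclodeca[b]furan-4-yl 2-methylpropanoate
Conditions: DMAP (cat.), Et3N, CH2Cl2, 0 °C → rt
Reagents that add atoms: none
Why: DMAP-catalysed acylation of the only free hydroxyl with retention at C8; the descriptor at the ring-fusion carbon changes from R to S only through CIP priorities.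

Step 20
Reactants: 30 (3aS,4R,6E,10R,11aR)-6,10-bis({[tert-butyl(dimethyl)silyl]oxy}methyl)-3-methylidene-2-oxo-2,3,3a,4,5,8,9,10,11,11a-decahydrocyclodeca[b]furan-4-yl 2-methylpropanoate
Product: 31 (3aS,4R,6E,10R,11aR)-6,10-bis(hydroxymethyl)-3-methylidene-2-oxo-2,3,3a,4,5,8,9,10,11,11a-decahydrocyclodeca[b]furan-4-yl 2-methylpropanoate
Conditions: HF·pyridine, pyridine, THF, 0 °C → rt
Reagents that add atoms: none
Why: Acidic fluoride removes both primary TBS ethers without the basic conditions that could move the isobutyrate or add to the methylene lactone.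

**Compound list**

1 | (S)-4-benzyloxazolidin-2-one | O=C1OC[C@H](Cc2ccccc2)N1 | starting material
2 | methyl 5-chloro-5-oxopentanoate | COC(=O)CCCC(Cl)=O | starting material
3 | methyl 5-[(4S)-4-benzyl-2-oxo-1,3-oxazolidin-3-yl]-5-oxopentanoate | COC(=O)CCCC(=O)N1[C@@H](Cc2ccccc2)COC1=O | intermediate
4 | allyl iodide | C=CCI | starting material
5 | methyl (4R)-4-{[(4S)-4-benzyl-2-oxo-1,3-oxazolidin-3-yl]carbonyl}hept-6-enoate | COC(=O)CC[C@H](CC=C)C(=O)N1[C@@H](Cc2ccccc2)COC1=O | intermediate
6 | methyl (4R)-4-{[(4S)-4-benzyl-2-oxo-1,3-oxazolidin-3-yl]carbonyl}-6,6-dimethoxyhexanoate | COC(=O)CC[C@H](CC(OC)OC)C(=O)N1[C@@H](Cc2ccccc2)COC1=O | intermediate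
7 | methyl (4R)-4-(hydroxymethyl)-6,6-dimethoxyhexanoate | COC(=O)CC[C@H](CC(OC)OC)CO | intermediate
8 | (5R)-5-(2,2-dimethoxyethyl)oxan-2-one | O=C1CC[C@H](CC(OC)OC)CO1 | intermediate
9 | (5R)-5-(2,2-dimethoxyethyl)oxan-2-ol (anomer mixture) | OC1CC[C@H](CC(OC)OC)CO1 | intermediate
10 | (S)-glycidol | OC[C@H]1CO1 | starting material
11 | (2R)-2-{[(4-methoxyphenyl)methoxy]methyl}oxirane | COc1ccc(COC[C@H]2CO2)cc1 | intermediate
12 | triethyl phosphonoacetate | CCOC(=O)CP(=O)(OCC)OCC | starting material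
13 | ethyl (4R)-2-(diethoxyphosphoryl)-4-hydroxy-5-[(4-methoxyphenyl)methoxy]pentanoate (formed as its sodium alkoxide, drawn neutral) | CCOC(=O)C(C[C@@H](O)COCc1ccc(OC)cc1)P(=O)(OCC)OCC | intermediate
14 | diethyl [(5R)-5-{[(4-methoxyphenyl)methoxy]methyl}-2-oxooxolan-3-yl]phosphonate (C3 epimers) | CCOP(=O)(OCC)C1C[C@H](COCc2ccc(OC)cc2)OC1=O | intermediate
15 | (3E,5R)-3-[(4R)-4-(hydroxymethyl)-6,6-dimethoxyhexylidene]-5-{[(4-methoxyphenyl)methoxy]methyl}oxolan-2-one | O=C1O[C@@H](COCc2ccc(OC)cc2)C/C1=C\CC[C@@H](CO)CC(OC)OC | intermediate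
16 | (2R,4E,8R)-4,8-bis(hydroxymethyl)-10,10-dimethoxy-1-[(4-methoxyphenyl)methoxy]dec-4-en-2-ol | OC/C(=C/CC[C@@H](CO)CC(OC)OC)C[C@@H](O)COCc1ccc(OC)cc1 | intermediate
17 | (2R,4E,8R)-4,8-bis({[tert-butyl(dimethyl)silyl]oxy}methyl)-10,10-dimethoxy-1-[(4-methoxyphenyl)methoxy]dec-4-en-2-ol | CC(C)(C)[Si](C)(C)OC/C(=C/CC[C@@H](CO[Si](C)(C)C(C)(C)C)CC(OC)OC)C[C@@H](O)COCc1ccc(OC)cc1 | intermediate
18 | (4R)-4-[(2E,6R)-2,6-bis({[tert-butyl(dimethyl)silyl]oxy}methyl)-8,8-dimethoxyoct-2-en-1-yl]-2-(4-methoxyphenyl)-1,3-dioxolane (acetal epimers) | CC(C)(C)[Si](C)(C)OC/C(=C/CC[C@@H](CO[Si](C)(C)C(C)(C)C)CC(OC)OC)C[C@@H]1COC(c2ccc(OC)cc2)O1 | intermediate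
19 | (2R,4E,8R)-4,8-bis({[tert-butyl(dimethyl)silyl]oxy}methyl)-10,10-dimethoxy-2-[(4-methoxyphenyl)methoxy]dec-4-en-1-ol | CC(C)(C)[Si](C)(C)OC/C(=C/CC[C@@H](CO[Si](C)(C)C(C)(C)C)CC(OC)OC)C[C@@H](OCc1ccc(OC)cc1)CO | intermediate
20 | (2R,4E,8R)-4,8-bis({[tert-butyl(dimethyl)silyl]oxy}methyl)-10,10-dimethoxy-2-[(4-methoxyphenyl)methoxy]dec-4-enal | CC(C)(C)[Si](C)(C)OC/C(=C/CC[C@@H](CO[Si](C)(C)C(C)(C)C)CC(OC)OC)C[C@@H](OCc1ccc(OC)cc1)C=O | intermediate
21 | methyl acrylate | C=CC(=O)OC | starting material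
22 | methyl (4R,6E,10R)-6,10-bis({[tert-butyl(dimethyl)silyl]oxy}methyl)-3-hydroxy-12,12-dimethoxy-4-[(4-methoxyphenyl)methoxy]-2-methylidenedodec-6-enoate (C3 epimers) | CC(C)(C)[Si](C)(C)OC/C(=C/CC[C@@H](CO[Si](C)(C)C(C)(C)C)CC(OC)OC)C[C@@H](OCc1ccc(OC)cc1)C(O)C(=C)C(=O)OC | intermediate
23 | methyl (2Z,4R,6E,10R)-2-(bromomethyl)-6,10-bis({[tert-butyl(dimethyl)silyl]oxy}methyl)-12,12-dimethoxy-4-[(4-methoxyphenyl)methoxy]dodeca-2,6-dienoate | CC(C)(C)[Si](C)(C)OC/C(=C/CC[C@@H](CO[Si](C)(C)C(C)(C)C)CC(OC)OC)C[C@@H](OCc1ccc(OC)cc1)/C=C(\CBr)C(=O)OC | intermediate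
24 | methyl (2Z,4R,6E,10R)-2-(bromomethyl)-6,10-bis({[tert-butyl(dimethyl)silyl]oxy}methyl)-4-[(4-methoxyphenyl)methoxy]-12-oxododeca-2,6-dienoate | CC(C)(C)[Si](C)(C)OC/C(=C/CC[C@@H](CO[Si](C)(C)C(C)(C)C)CC=O)C[C@@H](OCc1ccc(OC)cc1)/C=C(\CBr)C(=O)OC | intermediate
25 | allylchromium dichloride derived from 24 (CrCl2 on C13 in place of bromine, solvent ligands omitted) | CC(C)(C)[Si](C)(C)OC/C(=C/CC[C@@H](CO[Si](C)(C)C(C)(C)C)CC=O)C[C@@H](OCc1ccc(OC)cc1)/C=C(\C[Cr](Cl)Cl)C(=O)OC | intermediate
26 | ring-closed ten-membered hydroxy ester, methyl 2-(cyclodecenyl)acrylate with C6 hydroxyl, configuration as in 27 (formed as its chromium alkoxide, drawn as the free alcohol) | O[C@@H]1C[C@H](CO[Si](C)(C)C(C)(C)C)CC/C=C(/CO[Si](C)(C)C(C)(C)C)C[C@@H](OCc2ccc(OC)cc2)[C@H]1C(=C)C(=O)OC | intermediate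
27 | (3aR,4R,6E,10R,11aR)-6,10-bis({[tert-butyl(dimethyl)silyl]oxy}methyl)-4-[(4-methoxyphenyl)methoxy]-3-methylidene-3a,4,5,8,9,10,11,11a-octahydrocyclodeca[b]furan-2(3H)-one | C=C1C(=O)O[C@@H]2C[C@H](CO[Si](C)(C)C(C)(C)C)CC/C=C(/CO[Si](C)(C)C(C)(C)C)C[C@@H](OCc3ccc(OC)cc3)[C@@H]12 | intermediate
28 | (3aR,4R,6E,10R,11aR)-6,10-bis({[tert-butyl(dimethyl)silyl]oxy}methyl)-4-hydroxy-3-methylidene-3a,4,5,8,9,10,11,11a-octahydrocyclodeca[b]furan-2(3H)-one | C=C1C(=O)O[C@@H]2C[C@H](CO[Si](C)(C)C(C)(C)C)CC/C=C(/CO[Si](C)(C)C(C)(C)C)C[C@@H](O)[C@@H]12 | intermediate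
29 | isobutyric anhydride | CC(C)C(=O)OC(=O)C(C)C | starting material
30 | (3aS,4R,6E,10R,11aR)-6,10-bis({[tert-butyl(dimethyl)silyl]oxy}methyl)-3-methylidene-2-oxo-2,3,3a,4,5,8,9,10,11,11a-decahydrocyclodeca[b]furan-4-yl 2-methylpropanoate | C=C1C(=O)O[C@@H]2C[C@H](CO[Si](C)(C)C(C)(C)C)CC/C=C(/CO[Si](C)(C)C(C)(C)C)C[C@@H](OC(=O)C(C)C)[C@@H]12 | intermediate
31 | (3aS,4R,6E,10R,11aR)-6,10-bis(hydroxymethyl)-3-methylidene-2-oxo-2,3,3a,4,5,8,9,10,11,11a-decahydrocyclodeca[b]furan-4-yl 2-methylpropanoate | C=C1C(=O)O[C@@H]2C[C@H](CO)CC/C=C(/CO)C[C@@H](OC(=O)C(C)C)[C@@H]12 | target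

**Step count and risks**

Total step count: 20. Longest linear sequence: 18 (steps 1–5 and 8–20).

Steps most likely to fail:

1. Step 17. What may go wrong: oligomerisation instead of ring closure; closure through the alternative chair with C8 axial, which would lead to the cis-fused lactone; addition to the other C7 face; or 1,4-elimination of the C8 alkoxide from the allylchromium. Fallback: setting out from bromide 23, the ester is taken out of the allyl unit so that only the carbocycle is closed by chromium. i-Bu2AlH (CH2Cl2, −78 °C) should reduce the methyl ester to the primary allylic alcohol, bromo alcohol F1. PPTS in wet acetone should then unmask the C6 aldehyde, giving hydroxy aldehyde F2. CrCl2 in THF at high dilution should close the ten-membered ring through an ester-free 2-substituted allylchromium, the reagent class for which anti-selective closure of germacrane rings is established, giving ring diol F3. MnO2 in CH2Cl2 should oxidise the allylic C12 alcohol to the enal, whose lactol with O6 is oxidised further to the lactone, and the route is rejoined at 27.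

2. Step 14. What may go wrong: slow conversion, with base-mediated enolisation of the α-alkoxy aldehyde eroding the C8 configuration during the long reaction time. Fallback: setting out from aldehyde 20, the amine-catalysed reaction is replaced by vinylalumination. Methyl propiolate is hydroaluminated with i-Bu2AlH and N-methylmorpholine N-oxide in THF at 0 °C to the α-(methoxycarbonyl)vinyl aluminium reagent, which should add to 20 at −78 → 0 °C within hours and without free base, giving the same allylic alcohol and rejoining the route at 22.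

3. Step 8. What may go wrong: oxa-Michael closure of the liberated C15 alkoxide onto the newly formed alkylidene lactone (tetrahydropyran formation), together with incomplete E selectivity. Fallback: setting out from lactone 8, the hydroxyl is capped before the olefination. MeNH(OMe)·HCl with AlMe3 (CH2Cl2, 0 °C) should open the lactone to hydroxy Weinreb amide F4. TBSCl and imidazole give silyl ether F5, and i-Bu2AlH (THF, −78 °C) gives aldehyde F6. The same Horner–Wadsworth–Emmons reaction with 14 (LiCl, DBU, MeCN) gives silylated alkylidene lactone F7, now without a free alkoxide. i-Bu2AlH then gives diol F8, and one equivalent of TBSCl with imidazole silylates the primary allylic hydroxyl, rejoining the route at 17.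

Further compounds
F1 | step 17 | (2Z,4R,6E,10R)-2-(bromomethyl)-6,10-bis({[tert-butyl(dimethyl)silyl]oxy}methyl)-12,12-dimethoxy-4-[(4-methoxyphenyl)methoxy]dodeca-2,6-dien-1-ol | CC(C)(C)[Si](C)(C)OC/C(=C/CC[C@@H](CO[Si](C)(C)C(C)(C)C)CC(OC)OC)C[C@@H](OCc1ccc(OC)cc1)/C=C(\CBr)CO
F2 | step 17 | (3R,5E,9R,11Z)-11-(bromomethyl)-3,7-bis({[tert-butyl(dimethyl)silyl]oxy}methyl)-12-hydroxy-9-[(4-methoxyphenyl)methoxy]dodeca-5,10-dienal | CC(C)(C)[Si](C)(C)OC/C(=C/CC[C@@H](CO[Si](C)(C)C(C)(C)C)CC=O)C[C@@H](OCc1ccc(OC)cc1)/C=C(\CBr)CO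
F3 | step 17 | ring diol: ten-membered carbocycle of 27 with free C6 hydroxyl and a 3-hydroxyprop-1-en-2-yl group on C7 | O[C@@H]1C[C@H](CO[Si](C)(C)C(C)(C)C)CC/C=C(/CO[Si](C)(C)C(C)(C)C)C[C@@H](OCc2ccc(OC)cc2)[C@H]1C(=C)CO
F0 | step 14 | none | none
F4 | step 8 | (4R)-4-(hydroxymethyl)-N,6,6-trimethoxy-N-methylhexanamide | CON(C)C(=O)CC[C@H](CC(OC)OC)CO
F5 | step 8 | (4R)-4-({[tert-butyl(dimethyl)silyl]oxy}methyl)-N,6,6-trimethoxy-N-methylhexanamide | CON(C)C(=O)CC[C@H](CC(OC)OC)CO[Si](C)(C)C(C)(C)C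
F6 | step 8 | (4R)-4-({[tert-butyl(dimethyl)silyl]oxy}methyl)-6,6-dimethoxyhexanal | O=CCC[C@H](CC(OC)OC)CO[Si](C)(C)C(C)(C)C
F7 | step 8 | (3E,5R)-3-[(4R)-4-({[tert-butyl(dimethyl)silyl]oxy}methyl)-6,6-dimethoxyhexylidene]-5-{[(4-methoxyphenyl)methoxy]methyl}oxolan-2-one | O=C1O[C@@H](COCc2ccc(OC)cc2)C/C1=C\CC[C@@H](CO[Si](C)(C)C(C)(C)C)CC(OC)OC
F8 | step 8 | (2R,4E,8R)-8-({[tert-butyl(dimethyl)silyl]oxy}methyl)-4-(hydroxymethyl)-10,10-dimethoxy-1-[(4-methoxyphenyl)methoxy]dec-4-en-2-ol | OC/C(=C/CC[C@@H](CO[Si](C)(C)C(C)(C)C)CC(OC)OC)C[C@@H](O)COCc1ccc(OC)cc1
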